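Cuts: (a) C7'–C8', an aldol bond between a ring B aldehyde and a homovanillic acid imide; (b) C3–C3a of the dihydrobenzofuran; (c) the bond from C2 to ring A, an aryl conjugate addition to a chromone.
Enabling feature: ring B carbon C3a and the exocyclic carbon C9 are both bonded to C3. Exchanging the C3–C3a bond for a C9–C3a bond enlarges the furan ring to the pyranone of a flavanone, whose only stereocentre is C2, the carbon that carries ring A.
Forward order: acetophenone to chromone (pyranone ring closed), aryl addition to the (2S)-flavanone, oxidative contraction to the trans dihydrobenzofuran ester, aldehyde at C5, aldol with the ring C imide, reduction and desilylation.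
Stereochemistry: C2 from the chiral pyridine-oxazoline palladium catalyst; C3 relayed from C2 in the contraction (trans); C7' and C8' from the (4S)-benzyl oxazolidinone in a syn-aldol.

Key step: step 6

Labels: O1, C2 (bears ring A, the pendant guaiacyl ring), C3, C3a to C7a (ring B, the fused benzo ring) and C9 (the one-carbon arm on C3) keep these labels in the flavanone, where C9 is the carbonyl carbon; the side chain is C7' (carbinol), C8', C9', and ring C is the guaiacyl ring on C8'.
Assumption: the pyridine-oxazoline palladium catalyst is taken to attack the chromone with the facial sense it shows for 3-substituted cyclohexenones, so the (R)-ligand is specified for the (2S)-flavanone; if the sense proves opposite, the (S)-ligand is used with no other change.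

Step 1
Reactants: 1 1-(2-hydroxy-3-methoxyphenyl)ethanone
Product: 2 1-(5-bromo-2-hydroxy-3-methoxyphenyl)ethanone
Conditions: NBS, MeCN, 0 °C to rt
Reagents that add atoms: N-bromosuccinimide, O=C1CCC(=O)N1Br
Why: Electrophilic aromatic bromination of an activated phenol, in which the hydroxyl group directs to its para position C5 because both ortho positions are blocked by the acetyl and methoxy groups.

Step 2
Reactants: 2 1-(5-bromo-2-hydroxy-3-methoxyphenyl)ethanone
Product: 4 6-bromo-8-methoxy-4H-chromen-4-one, via enaminone 3 (not isolated)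
Conditions: Me2NCH(OMe)2, toluene, 100 °C; then conc. HCl, CH2Cl2, 40 °C
Reagents that add atoms: N,N-dimethylformamide dimethyl acetal, COC(OC)N(C)C
Why: Enaminone condensation of the methyl ketone with the formamide acetal, then acid-promoted 6-endo-trig attack of the phenol on the enaminone with loss of dimethylamine, the standard enaminone route to chromones.

Step 3
Reactants: 5 2-methoxy-4-(4,4,5,5-tetramethyl-1,3,2-dioxaborolan-2-yl)phenol
Product: 6 2-methoxy-4-(4,4,5,5-tetramethyl-1,3,2-dioxaborolan-2-yl)phenyl methanesulfonate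
Conditions: MsCl, Et3N, CH2Cl2, 0 °C
Reagents that add atoms: methanesulfonyl chloride, CS(=O)(=O)Cl
Why: O-Sulfonylation of the phenol under amine base, which leaves the pinacol boronate untouched and installs the electron-withdrawing group that ring A needs in the key step.

Step 4
Reactants: 6 2-methoxy-4-(4,4,5,5-tetramethyl-1,3,2-dioxaborolan-2-yl)phenyl methanesulfonate
Product: 7 [3-methoxy-4-(methylsulfonyloxy)phenyl]boronic acid
Conditions: NaIO4, NH4OAc, acetone/H2O, rt
Reagents that add atoms: water, O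
Why: Oxidative pinacol cleavage, in which the boronate is in hydrolytic equilibrium with the boronic acid and periodate removes the released diol as acetone, while the aryl mesylate is inert at neutral pH.

Step 5
Reactants: 4 6-bromo-8-methoxy-4H-chromen-4-one; 7 [3-methoxy-4-(methylsulfonyloxy)phenyl]boronic acid
Product: 8 4-[(2S)-6-bromo-8-methoxy-4-oxo-3,4-dihydro-2H-chromen-2-yl]-2-methoxyphenyl methanesulfonate
Conditions: Pd(OCOCF3)2 (5 mol %), (R)-t-BuPyOx [(R)-4-tert-butyl-2-(pyridin-2-yl)-4,5-dihydrooxazole] (6 mol %), NH4PF6 (30 mol %), H2O (5 equiv), ClCH2CH2Cl, 60 °C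
Reagents that add atoms: none
Why: Asymmetric conjugate addition of an arylboronic acid under cationic divalent palladium catalysis (transmetalation, insertion of C2=C3 into the Pd–aryl bond, protonolysis of the palladium enolate), in which the tert-butyl group of the ligand shields one face so that C2 is set as S, and the aryl bromide and mesylate stay inert because no zerovalent palladium is formed.

Step 6
Reactants: 8 4-[(2S)-6-bromo-8-methoxy-4-oxo-3,4-dihydro-2H-chromen-2-yl]-2-methoxyphenyl methanesulfonate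
Product: 11 methyl (2S,3S)-5-bromo-7-methoxy-2-[3-methoxy-4-(methylsulfonyloxy)phenyl]-2,3-dihydro-1-benzofuran-3-carboxylate, via enol ether 9 (not isolated), via iodane ketal 10 (not isolated)
Conditions: PhI(OAc)2 (1.2 equiv), conc. H2SO4, HC(OMe)3, 0 °C to rt; then aq. NaHCO3
Reagents that add atoms: trimethyl orthoformate, COC(OC)OC; water, O
Why: Acid and HC(OMe)3 turn the C9 ketone into enol ether 9, trivalent iodine bonds to C3 on the face away from ring A and methanol caps C9, giving ketal 10 in which the phenyliodanyl group and ring A are trans and both equatorial. In 10 the ring bond C9–C3a lies antiperiplanar to the C3–I bond, so C3a shifts from C9 to C3 with inversion at C3 as iodobenzene and acetate leave, and the dimethoxycarbenium ion left at C9 is hydrolysed to the methyl ester on work-up. The closest known reaction type is the oxidative ring contraction of flavanones to trans methyl 2-aryl-2,3-dihydrobenzofuran-3-carboxylates by PhI(OAc)2 or Tl(NO3)3 in trimethyl orthoformate, a semipinacol-like 1,2-aryl shift. The dihydrofuran ring is closed not by an end-to-end cyclisation but by contraction of the pyranone: C3–C3a forms through a bridged three-centre (3-exo-tet, phenonium-like) displacement at C3 while C9–C3a breaks. The one new stereocentre, C3, is controlled by C2, because trans iodination followed by a shift with inversion places the ester arm trans to ring A (2S,3S), which is also the more stable epimer of this enolisable ester. The step needs C3a of ring B to migrate in preference to ring A (whose shift from C2 would end in an isoflavone), to capture of C3 by methanol and to dehydrogenation to the flavone; the ring oxygen ortho to C3a makes ring B electron-rich, the diequatorial geometry aligns only the ring bond with the leaving group, and the mesylate keeps ring A a poor migrating group.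

Step 7
Reactants: 11 methyl (2S,3S)-5-bromo-7-methoxy-2-[3-methoxy-4-(methylsulfonyloxy)phenyl]-2,3-dihydro-1-benzofuran-3-carboxylate
Product: 12 4-[(2S,3R)-5-bromo-3-(hydroxymethyl)-7-methoxy-2,3-dihydro-1-benzofuran-2-yl]-2-methoxyphenol
Conditions: LiAlH4, THF, 0 °C to rt; then aq. Rochelle salt
Reagents that add atoms: none
Why: Hydride reduction in which LiAlH4 converts the methyl ester into the primary alcohol and cleaves the aryl mesylate at the S–O bond to the phenoxide, while the aryl bromide and the benzylic C2–O1 ether should not react at or below room temperature and C3 loses its acidity once the ester is reduced (the descriptor at C3 changes from S to R by priority only).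

Step 8
Reactants: 12 4-[(2S,3R)-5-bromo-3-(hydroxymethyl)-7-methoxy-2,3-dihydro-1-benzofuran-2-yl]-2-methoxyphenol
Product: 13 (2S,3R)-5-bromo-2-[4-(tert-butyldimethylsilyloxy)-3-methoxyphenyl]-3-[(tert-butyldimethylsilyloxy)methyl]-7-methoxy-2,3-dihydro-1-benzofuran
Conditions: TBSCl, imidazole, DMF, rt
Reagents that add atoms: tert-butyldimethylsilyl chloride, CC(C)(C)[Si](C)(C)Cl
Why: Silylation of the phenol and the primary alcohol gives ethers that withstand the organolithium, boron enolate and borohydride steps and are removed together by fluoride at the end.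

Step 9
Reactants: 13 (2S,3R)-5-bromo-2-[4-(tert-butyldimethylsilyloxy)-3-methoxyphenyl]-3-[(tert-butyldimethylsilyloxy)methyl]-7-methoxy-2,3-dihydro-1-benzofuran
Product: 15 (2S,3R)-2-[4-(tert-butyldimethylsilyloxy)-3-methoxyphenyl]-3-[(tert-butyldimethylsilyloxy)methyl]-7-methoxy-2,3-dihydro-1-benzofuran-5-carbaldehyde, via aryllithium 14 (not isolated)
Conditions: n-BuLi, THF, −78 °C; then DMF, −78 to 0 °C; then H2O
Reagents that add atoms: N,N-dimethylformamide, CN(C)C=O
Why: Bromine–lithium exchange at −78 °C is faster than deprotonation at the benzylic C2–H or attack on the silyl ethers, and the aryllithium is formylated by DMF through a hemiaminal alkoxide that releases the aldehyde only on aqueous quench.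

Step 10
Reactants: 16 (4-hydroxy-3-methoxyphenyl)acetic acid (homovanillic acid)
Product: 18 [4-(tert-butyldimethylsilyloxy)-3-methoxyphenyl]acetic acid, via silyl ester 17 (not isolated)
Conditions: TBSCl (2.5 equiv), imidazole, DMF, rt; then AcOH, THF/H2O, rt
Reagents that add atoms: tert-butyldimethylsilyl chloride, CC(C)(C)[Si](C)(C)Cl
Why: Exhaustive silylation followed by selective hydrolysis of the far more labile silyl ester under mild aqueous acid, which leaves the aryl silyl ether in place.

Step 11
Reactants: 18 [4-(tert-butyldimethylsilyloxy)-3-methoxyphenyl]acetic acid; 19 (4S)-4-benzyl-1,3-oxazolidin-2-one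
Product: 21 (4S)-4-benzyl-3-{[4-(tert-butyldimethylsilyloxy)-3-methoxyphenyl]acetyl}-1,3-oxazolidin-2-one, via mixed anhydride 20 (not isolated)
Conditions: PivCl, Et3N, THF, −20 °C; then LiCl, 19, −20 °C to rt
Reagents that add atoms: none
Why: N-Acylation of the oxazolidinone through the mixed pivalic anhydride, in which LiCl activates the oxazolidinone so that triethylamine suffices as base and attack occurs at the less hindered arylacetyl carbonyl.

Step 12
Reactants: 21 (4S)-4-benzyl-3-{[4-(tert-butyldimethylsilyloxy)-3-methoxyphenyl]acetyl}-1,3-oxazolidin-2-one; 15 (2S,3R)-2-[4-(tert-butyldimethylsilyloxy)-3-methoxyphenyl]-3-[(tert-butyldimethylsilyloxy)methyl]-7-methoxy-2,3-dihydro-1-benzofuran-5-carbaldehyde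
Product: 23 (4S)-4-benzyl-3-[(2S,3S)-2-[4-(tert-butyldimethylsilyloxy)-3-methoxyphenyl]-3-{(2S,3R)-2-[4-(tert-butyldimethylsilyloxy)-3-methoxyphenyl]-3-[(tert-butyldimethylsilyloxy)methyl]-7-methoxy-2,3-dihydro-1-benzofuran-5-yl}-3-hydroxypropanoyl]-1,3-oxazolidin-2-one, via boron enolate 22 (not isolated)
Conditions: 21 (1.3 equiv), Bu2BOTf, i-Pr2NEt, CH2Cl2, −78 to 0 °C; then 15, −78 to 0 °C; then pH 7 phosphate buffer, MeOH, 30% H2O2, 0 °C
Reagents that add atoms: none
Why: Evans syn-aldol addition in which the Z boron enolate reacts through a closed chair (Zimmerman–Traxler) transition state on the enolate face away from the benzyl group of the (4S)-auxiliary, setting C8' and C7' together as the syn (2S,3S) aldol, which becomes (7'S,8'R) after reduction.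

Step 13
Reactants: 23 the syn-aldol imide of step 12
Product: 24 (1S,2R)-2-[4-(tert-butyldimethylsilyloxy)-3-methoxyphenyl]-1-{(2S,3R)-2-[4-(tert-butyldimethylsilyloxy)-3-methoxyphenyl]-3-[(tert-butyldimethylsilyloxy)methyl]-7-methoxy-2,3-dihydro-1-benzofuran-5-yl}propane-1,3-diol
Conditions: LiBH4, MeOH (1 equiv), THF, 0 °C
Reagents that add atoms: none
Why: Reductive cleavage of the N-acyl oxazolidinone, in which the borohydride attacks the exocyclic imide carbonyl, releases the auxiliary and gives the primary alcohol without touching the silyl ethers, the low temperature holding back retro-aldol cleavage and epimerisation at C8'.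

Step 14
Reactants: 24 the tris-silylated 1,3-diol of step 13
Product: 25 (1S,2R)-1-[(2S,3R)-2-(4-hydroxy-3-methoxyphenyl)-3-(hydroxymethyl)-7-methoxy-2,3-dihydro-1-benzofuran-5-yl]-2-(4-hydroxy-3-methoxyphenyl)propane-1,3-diol
Conditions: Bu4NF, AcOH, THF, 0 °C to rt
Reagents that add atoms: none
Why: Fluoride-mediated cleavage of the three silyl ethers, buffered with acetic acid so that the phenoxides are protonated as they form and neither the dihydrobenzofuran ring nor the benzylic alcohol at C7' meets strong base or acid.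

Compound list
1 | 1-(2-hydroxy-3-methoxyphenyl)ethanone | CC(=O)c1cccc(OC)c1O | starting material
2 | 1-(5-bromo-2-hydroxy-3-methoxyphenyl)ethanone | CC(=O)c1cc(Br)cc(OC)c1O | intermediate
3 | (E)-1-(5-bromo-2-hydroxy-3-methoxyphenyl)-3-(dimethylamino)prop-2-en-1-one (enaminone) | CN(C)/C=C/C(=O)c1cc(Br)cc(OC)c1O | intermediate
4 | 6-bromo-8-methoxy-4H-chromen-4-one | O=c1ccoc2c(OC)cc(Br)cc12 | intermediate
5 | 2-methoxy-4-(4,4,5,5-tetramethyl-1,3,2-dioxaborolan-2-yl)phenol | COc1cc(B2OC(C)(C)C(C)(C)O2)ccc1O | starting material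
6 | 2-methoxy-4-(4,4,5,5-tetramethyl-1,3,2-dioxaborolan-2-yl)phenyl methanesulfonate | COc1cc(B2OC(C)(C)C(C)(C)O2)ccc1OS(C)(=O)=O | intermediate
7 | [3-methoxy-4-(methylsulfonyloxy)phenyl]boronic acid | COc1cc(B(O)O)ccc1OS(C)(=O)=O | intermediate
8 | 4-[(2S)-6-bromo-8-methoxy-4-oxo-3,4-dihydro-2H-chromen-2-yl]-2-methoxyphenyl methanesulfonate | COc1cc([C@H]2Oc3c(OC)cc(Br)cc3C(=O)C2)ccc1OS(C)(=O)=O | intermediate
9 | 4-[(2S)-6-bromo-4,8-dimethoxy-2H-chromen-2-yl]-2-methoxyphenyl methanesulfonate (enol ether) | COc1cc([C@H]2Oc3c(OC)cc(Br)cc3C(OC)=C2)ccc1OS(C)(=O)=O | intermediate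
10 | 4-[(2R,3R)-3-[acetoxy(phenyl)iodanyl]-6-bromo-4,4,8-trimethoxy-3,4-dihydro-2H-chromen-2-yl]-2-methoxyphenyl methanesulfonate (2,3-trans; C2 geometry as in 8, descriptor changed by priority only) | COc1cc([C@H]2Oc3c(OC)cc(Br)cc3C(OC)(OC)[C@@H]2I(OC(C)=O)c2ccccc2)ccc1OS(C)(=O)=O | intermediate
11 | methyl (2S,3S)-5-bromo-7-methoxy-2-[3-methoxy-4-(methylsulfonyloxy)phenyl]-2,3-dihydro-1-benzofuran-3-carboxylate (trans) | COc1cc([C@H]2Oc3c(OC)cc(Br)cc3[C@@H]2C(=O)OC)ccc1OS(C)(=O)=O | intermediate
12 | 4-[(2S,3R)-5-bromo-3-(hydroxymethyl)-7-methoxy-2,3-dihydro-1-benzofuran-2-yl]-2-methoxyphenol | COc1cc([C@H]2Oc3c(OC)cc(Br)cc3[C@@H]2CO)ccc1O | intermediate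
13 | (2S,3R)-5-bromo-2-[4-(tert-butyldimethylsilyloxy)-3-methoxyphenyl]-3-[(tert-butyldimethylsilyloxy)methyl]-7-methoxy-2,3-dihydro-1-benzofuran | COc1cc([C@H]2Oc3c(OC)cc(Br)cc3[C@@H]2CO[Si](C)(C)C(C)(C)C)ccc1O[Si](C)(C)C(C)(C)C | intermediate
14 | [(2S,3R)-2-[4-(tert-butyldimethylsilyloxy)-3-methoxyphenyl]-3-[(tert-butyldimethylsilyloxy)methyl]-7-methoxy-2,3-dihydro-1-benzofuran-5-yl]lithium | COc1cc([C@H]2Oc3c(OC)cc([Li])cc3[C@@H]2CO[Si](C)(C)C(C)(C)C)ccc1O[Si](C)(C)C(C)(C)C | intermediate
15 | (2S,3R)-2-[4-(tert-butyldimethylsilyloxy)-3-methoxyphenyl]-3-[(tert-butyldimethylsilyloxy)methyl]-7-methoxy-2,3-dihydro-1-benzofuran-5-carbaldehyde | COc1cc([C@H]2Oc3c(OC)cc(C=O)cc3[C@@H]2CO[Si](C)(C)C(C)(C)C)ccc1O[Si](C)(C)C(C)(C)C | intermediate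
16 | (4-hydroxy-3-methoxyphenyl)acetic acid (homovanillic acid) | COc1cc(CC(=O)O)ccc1O | starting material
17 | tert-butyldimethylsilyl [4-(tert-butyldimethylsilyloxy)-3-methoxyphenyl]acetate | COc1cc(CC(=O)O[Si](C)(C)C(C)(C)C)ccc1O[Si](C)(C)C(C)(C)C | intermediate
18 | [4-(tert-butyldimethylsilyloxy)-3-methoxyphenyl]acetic acid | COc1cc(CC(=O)O)ccc1O[Si](C)(C)C(C)(C)C | intermediate
19 | (4S)-4-benzyl-1,3-oxazolidin-2-one | O=C1OC[C@H](Cc2ccccc2)N1 | starting material
20 | [4-(tert-butyldimethylsilyloxy)-3-methoxyphenyl]acetic pivalic anhydride | COc1cc(CC(=O)OC(=O)C(C)(C)C)ccc1O[Si](C)(C)C(C)(C)C | intermediate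
21 | (4S)-4-benzyl-3-{[4-(tert-butyldimethylsilyloxy)-3-methoxyphenyl]acetyl}-1,3-oxazolidin-2-one | COc1cc(CC(=O)N2[C@@H](Cc3ccccc3)COC2=O)ccc1O[Si](C)(C)C(C)(C)C | intermediate
22 | (4S)-4-benzyl-3-[(Z)-2-[4-(tert-butyldimethylsilyloxy)-3-methoxyphenyl]-1-(dibutylboranyloxy)ethenyl]-1,3-oxazolidin-2-one (Z boron enolate) | CCCCB(CCCC)O/C(=C\c1ccc(O[Si](C)(C)C(C)(C)C)c(OC)c1)N1[C@@H](Cc2ccccc2)COC1=O | intermediate
23 | (4S)-4-benzyl-3-[(2S,3S)-2-[4-(tert-butyldimethylsilyloxy)-3-methoxyphenyl]-3-{(2S,3R)-2-[4-(tert-butyldimethylsilyloxy)-3-methoxyphenyl]-3-[(tert-butyldimethylsilyloxy)methyl]-7-methoxy-2,3-dihydro-1-benzofuran-5-yl}-3-hydroxypropanoyl]-1,3-oxazolidin-2-one | COc1cc([C@H]2Oc3c(OC)cc([C@@H](O)[C@@H](C(=O)N4[C@@H](Cc5ccccc5)COC4=O)c4ccc(O[Si](C)(C)C(C)(C)C)c(OC)c4)cc3[C@@H]2CO[Si](C)(C)C(C)(C)C)ccc1O[Si](C)(C)C(C)(C)C | intermediate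
24 | (1S,2R)-2-[4-(tert-butyldimethylsilyloxy)-3-methoxyphenyl]-1-{(2S,3R)-2-[4-(tert-butyldimethylsilyloxy)-3-methoxyphenyl]-3-[(tert-butyldimethylsilyloxy)methyl]-7-methoxy-2,3-dihydro-1-benzofuran-5-yl}propane-1,3-diol | COc1cc([C@H]2Oc3c(OC)cc([C@@H](O)[C@@H](CO)c4ccc(O[Si](C)(C)C(C)(C)C)c(OC)c4)cc3[C@@H]2CO[Si](C)(C)C(C)(C)C)ccc1O[Si](C)(C)C(C)(C)C | intermediate
25 | (1S,2R)-1-[(2S,3R)-2-(4-hydroxy-3-methoxyphenyl)-3-(hydroxymethyl)-7-methoxy-2,3-dihydro-1-benzofuran-5-yl]-2-(4-hydroxy-3-methoxyphenyl)propane-1,3-diol | COc1cc([C@H]2Oc3c(OC)cc([C@@H](O)[C@@H](CO)c4ccc(O)c(OC)c4)cc3[C@@H]2CO)ccc1O | target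

Total step count: 14. Longest linear sequence: 10 steps (steps 1, 2, 5, 6, 7, 8, 9, 12, 13, 14, from compound 1); the boronic acid (steps 3 and 4) and the imide (steps 10 and 11) are made in side branches.

Steps most likely to fail

Step 6. The iodane ketal may go down other paths: loss of a proton to give the flavone, capture of C3 by methanol, migration of ring A, or acid-induced erosion of the C2 configuration. The fallback keeps the same C3–C3a bond formation but uses a carbene instead of an iodane. It sets out from 8, which is enolised at −78 °C with LiN(SiMe3)2 (the low temperature keeps the enolate from opening to the chalcone) and acylated with 2,2,2-trifluoroethyl trifluoroacetate to 4-[(2S)-6-bromo-8-methoxy-4-oxo-3-(trifluoroacetyl)chroman-2-yl]-2-methoxyphenyl methanesulfonate F1. Detrifluoroacetylative diazo transfer (MsN3, Et3N, H2O, MeCN) then gives the 3-diazoflavanone F2. Irradiation of F2 in methanol triggers a Wolff rearrangement in which C3a moves from C9 to the carbene carbon C3, and methanol traps the ketene as a mixture of 11 and its cis epimer, methyl (2S,3R)-5-bromo-7-methoxy-2-[3-methoxy-4-(methylsulfonyloxy)phenyl]-2,3-dihydro-1-benzofuran-3-carboxylate F3. DBU in toluene equilibrates F3 to the trans ester, and the route is rejoined at 11.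

Step 5. Insertion into the electron-rich 8-methoxychromone may be slow, the boronic acid may protodeboronate first, or facial discrimination may be poor. The fallback sets C2 by C–O instead of C–C bond formation and sets out from 2. The dianion of 2 (LiN(SiMe3)2, THF, −78 °C) is C-acylated with Boc2O to tert-butyl 3-(5-bromo-2-hydroxy-3-methoxyphenyl)-3-oxopropanoate F4. Vanillin is mesylated (MsCl, Et3N) to 4-formyl-2-methoxyphenyl methanesulfonate F5, and Knoevenagel condensation of F4 with F5 (piperidinium acetate, toluene, reflux) gives the alkylidene β-ketoester tert-butyl 2-(5-bromo-2-hydroxy-3-methoxybenzoyl)-3-[3-methoxy-4-(methylsulfonyloxy)phenyl]prop-2-enoate F6. A cinchona-derived bifunctional thiourea (the quinine or quinidine pseudoenantiomer that delivers the 2S series) catalyses the intramolecular oxa-Michael addition to tert-butyl (2S)-6-bromo-8-methoxy-2-[3-methoxy-4-(methylsulfonyloxy)phenyl]-4-oxochromane-3-carboxylate F7. TsOH in toluene at 80 °C removes the tert-butyl ester with decarboxylation, and the route is rejoined at 8.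

Step 7. Cleavage of the mesylate S–O bond may stay incomplete at temperatures where the aryl bromide is safe, and heating invites hydrodebromination. The fallback separates the two tasks and sets out from 11. LiBH4 in THF/MeOH at 0 °C reduces only the ester, giving 4-[(2S,3R)-5-bromo-3-(hydroxymethyl)-7-methoxy-2,3-dihydro-1-benzofuran-2-yl]-2-methoxyphenyl methanesulfonate F8. Hydrolysis of the sulfonate with KOH in MeOH/H2O at 50 °C then frees the phenol, and the route is rejoined at 12.

Further compounds
F1 | step 6 | 4-[(2S)-6-bromo-8-methoxy-4-oxo-3-(trifluoroacetyl)chroman-2-yl]-2-methoxyphenyl methanesulfonate (C3 unassigned, enolisable) | COc1cc([C@H]2Oc3c(OC)cc(Br)cc3C(=O)C2C(=O)C(F)(F)F)ccc1OS(C)(=O)=O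
F2 | step 6 | 4-[(2R)-6-bromo-3-diazo-8-methoxy-4-oxochroman-2-yl]-2-methoxyphenyl methanesulfonate (C2 geometry as in 8, descriptor changed by priority only) | COc1cc([C@H]2Oc3c(OC)cc(Br)cc3C(=O)C2=[N+]=[N-])ccc1OS(C)(=O)=O
F3 | step 6 | methyl (2S,3R)-5-bromo-7-methoxy-2-[3-methoxy-4-(methylsulfonyloxy)phenyl]-2,3-dihydro-1-benzofuran-3-carboxylate (cis) | COc1cc([C@H]2Oc3c(OC)cc(Br)cc3[C@H]2C(=O)OC)ccc1OS(C)(=O)=O
F4 | step 5 | tert-butyl 3-(5-bromo-2-hydroxy-3-methoxyphenyl)-3-oxopropanoate | CC(C)(C)OC(=O)CC(=O)c1cc(Br)cc(OC)c1O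
F5 | step 5 | 4-formyl-2-methoxyphenyl methanesulfonate | COc1cc(C=O)ccc1OS(C)(=O)=O
F6 | step 5 | tert-butyl 2-(5-bromo-2-hydroxy-3-methoxybenzoyl)-3-[3-methoxy-4-(methylsulfonyloxy)phenyl]prop-2-enoate (alkene geometry unassigned) | COc1cc(C=C(C(=O)OC(C)(C)C)C(=O)c2cc(Br)cc(OC)c2O)ccc1OS(C)(=O)=O
F7 | step 5 | tert-butyl (2S)-6-bromo-8-methoxy-2-[3-methoxy-4-(methylsulfonyloxy)phenyl]-4-oxochromane-3-carboxylate (C3 unassigned, enolisable) | COc1cc([C@H]2Oc3c(OC)cc(Br)cc3C(=O)C2C(=O)OC(C)(C)C)ccc1OS(C)(=O)=O
F8 | step 7 | 4-[(2S,3R)-5-bromo-3-(hydroxymethyl)-7-methoxy-2,3-dihydro-1-benzofuran-2-yl]-2-methoxyphenyl methanesulfonate | COc1cc([C@H]2Oc3c(OC)cc(Br)cc3[C@@H]2CO)ccc1OS(C)(=O)=O
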